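**Assumption:** the given SMILES is taken as the full definition of CNP0232260.1. Germacrane numbering is used in the explanations: ring C1–C10, lactone C11–C13 (C12 carbonyl, C13 methylene), C14 on C10, C15 on C4. Compounds 7–14 are mixtures of epimers at the lactol/acetal carbon, a centre that disappears in step 9.

## Retrosynthetic overview

1. Target ⇒ C8 ester by Mitsunobu inversion with (2S,3S)-epoxyangelic acid, C14 acetate, and Sharpless epoxidation of the C14 allylic alcohol (sets C1/C10).
2. Key C–C bond C7–C8: the lactone β-carbon C7, normally a Michael acceptor, is made nucleophilic as the allylindium of a 3-(bromomethyl)butenolide (β-acyl anion, homoenolate-type). It adds intramolecularly to the C8 aldehyde (masked as a lactol), closing the ten-membered ring, creating the α-methylene lactone and setting C7 and C8.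
3. Cyclisation precursor ⇒ ring-closing metathesis (butenolide), asymmetric vinylation (C6), and Still–Gennari olefination of a neryl-acetate-derived aldehyde with a phosphonosuccinate (fixes the C1=C10 geometry, brings C14, C9, C8).
4. Ring order: butenolide → ten-membered carbocycle → C1–C10 oxirane; the side-chain oxirane is made separately from angelic acid.

## Route

Step 1
Reactants: 1 neryl acetate [(2Z)-3,7-dimethylocta-2,6-dien-1-yl acetate]
Product: 2 (2Z)-3-methyl-6-oxohex-2-en-1-yl acetate
Conditions: O3 (1.0 equiv), CH2Cl2, pyridine, −78 °C; then Me2S, −78 °C → rt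
Reagents that add atoms: ozone, O=[O+][O-]
Why: Chemoselective ozonolysis with reductive work-up: the remote isopropylidene alkene is far more electron-rich than the alkene deactivated by the allylic acetate, so one equivalent of ozone cleaves only that end and leaves the Z alkene (future C4=C5) intact; no stereocentre is formed.

Step 2
Reactants: 3 methyl 2-[bis(2,2,2-trifluoroethoxy)phosphoryl]acetate; 4 methyl bromoacetate
Product: 5 dimethyl 2-[bis(2,2,2-trifluoroethoxy)phosphoryl]butanedioate (racemic)
Conditions: NaH, THF, 0 °C; then 4, 0 °C → rt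
Reagents that add atoms: none
Why: SN2 C-alkylation of the sodium phosphonoacetate anion gives the phosphonosuccinate carrying C10, C14, C9 and C8; its stereocentre is racemic and is destroyed in step 3.

Step 3
Reactants: 2 (2Z)-3-methyl-6-oxohex-2-en-1-yl acetate; 5 dimethyl 2-[bis(2,2,2-trifluoroethoxy)phosphoryl]butanedioate
Product: 6 dimethyl (2Z)-2-[(4Z)-6-acetoxy-4-methylhex-4-en-1-ylidene]butanedioate
Conditions: KN(SiMe3)2, 18-crown-6, THF, −78 °C; then 2, −78 °C
Reagents that add atoms: none
Why: Still–Gennari variant of the Horner–Wadsworth–Emmons olefination: the bis(trifluoroethyl) phosphonate with a dissociated potassium ion eliminates under kinetic control, placing the aldehyde chain (C2) cis to the conjugated ester (future C14) and trans to the CH2CO2Me arm (C9), which is the ring-trans C1=C10 geometry of the target.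

Step 4
Reactants: 6 dimethyl (2Z)-2-[(4Z)-6-acetoxy-4-methylhex-4-en-1-ylidene]butanedioate
Product: 8 (2Z,6Z)-6-(5-methoxyoxolan-3-ylidene)-3-methylhex-2-en-1-ol, via lactol 7 (not isolated)
Conditions: iBu2AlH (5.5 equiv), CH2Cl2, −78 °C; aq KNaC4H4O6 work-up; then MeOH, PPTS (cat.), rt
Reagents that add atoms: methanol, CO
Why: Temperature-controlled iBu2AlH reduction takes the conjugated ester to the C14 allylic alcohol and the acetate to the free C6 alcohol while the saturated ester stops at the aldehyde level (C8), which is captured by the C14 hydroxyl as the five-membered lactol 7; Fischer-type acetalisation with methanol then masks C8 and C14 together and leaves only the C6 alcohol free.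

Step 5
Reactants: 8 (2Z,6Z)-6-(5-methoxyoxolan-3-ylidene)-3-methylhex-2-en-1-ol
Product: 9 (2Z,6Z)-6-(5-methoxyoxolan-3-ylidene)-3-methylhex-2-enal
Conditions: TEMPO (10 mol %), PhI(OAc)2 (1.1 equiv), NaHCO3, CH2Cl2, 0 °C → rt
Reagents that add atoms: none
Why: Oxoammonium (TEMPO) oxidation of the only free, allylic primary alcohol gives the neral-type enal without Z-to-E isomerisation or over-oxidation; no stereocentre changes.

Step 6
Reactants: 9 (2Z,6Z)-6-(5-methoxyoxolan-3-ylidene)-3-methylhex-2-enal
Product: 10 (3S,4Z,8Z)-8-(5-methoxyoxolan-3-ylidene)-5-methylocta-1,4-dien-3-ol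
Conditions: CH2=CHMgBr (2.4 equiv) + ZnCl2 (1.2 equiv) → Zn(CH=CH2)2; (−)-MIB [(2S)-(−)-3-exo-morpholinoisoborneol, 10 mol %], toluene/THF, −30 → 0 °C; aq NH4Cl
Reagents that add atoms: vinylmagnesium bromide, C=C[Mg]Br (transferred through divinylzinc, C=C[Zn]C=C)
Why: Amino-alcohol-catalysed asymmetric 1,2-addition of a vinylzinc reagent to the enal: the (−)-MIB zinc complex is expected, by analogy with aryl and alkenyl aldehydes, to deliver vinyl to the Si face, setting C6 as S (the same spatial arrangement as 6R in the target; only the CIP priorities differ).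

Step 7
Reactants: 10 (3S,4Z,8Z)-8-(5-methoxyoxolan-3-ylidene)-5-methylocta-1,4-dien-3-ol; 11 2-(bromomethyl)prop-2-enoic acid
Product: 12 (3S,4Z,8Z)-8-(5-methoxyoxolan-3-ylidene)-5-methylocta-1,4-dien-3-yl 2-(bromomethyl)prop-2-enoate
Conditions: DIC, DMAP (5 mol %), CH2Cl2, −10 °C
Reagents that add atoms: none
Why: Steglich esterification (carbodiimide activation, little DMAP and low temperature to spare the allylic bromide) attaches the C11/C12/C13 unit to the C6 oxygen with retention at C6.

Step 8
Reactants: 12 (3S,4Z,8Z)-8-(5-methoxyoxolan-3-ylidene)-5-methylocta-1,4-dien-3-yl 2-(bromomethyl)prop-2-enoate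
Product: 13 (5R)-3-(bromomethyl)-5-[(1Z,5Z)-5-(5-methoxyoxolan-3-ylidene)-2-methylpent-1-en-1-yl]furan-2(5H)-one
Conditions: second-generation Grubbs catalyst RuCl2(=CHPh)(PCy3)(H2IMes) (5 mol %), CH2Cl2 (5 mM), 40 °C
Reagents that add atoms: none
Why: Ring-closing metathesis between the terminal vinyl group and the 1,1-disubstituted acrylate closes the butenolide (C7=C11) with loss of ethene; the trisubstituted alkenes do not react with the ruthenium carbene and C6 is untouched (now R by CIP).

Step 9
Reactants: 13 (5R)-3-(bromomethyl)-5-[(1Z,5Z)-5-(5-methoxyoxolan-3-ylidene)-2-methylpent-1-en-1-yl]furan-2(5H)-one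
Product: 15 (6R,7R,8S)-8,14-dihydroxygermacra-1(10),4,11(13)-trien-12,6-olide, via lactol 14 (not isolated)
Conditions: 1 M aq HCl/THF (1:4), rt; then slow addition to indium powder (In, 3 equiv), THF/sat. aq NH4Cl (3:1), 2 mM, rt
Reagents that add atoms: water, O
Why: Proposed new method: acid hydrolysis unmasks lactol 14 (in equilibrium with the C8 hydroxy-aldehyde) and indium inserts into the allylic C–Br bond, giving an allylindium in which the lactone β-carbon C7, normally a Michael acceptor, is the nucleophile (β-acyl anion, homoenolate-type); intramolecular γ-selective (SE2′) Barbier addition to the C8 carbonyl closes the ten-membered ring and releases the α-methylene lactone, with C8 bonding to C7 anti to the C6–C5 bond (trans-fused lactone, 7R) and the closed chair (Zimmerman–Traxler) transition state of this ring-locked allyl unit, aldehyde chain equatorial, giving the (8S) carbinol, which is deliberately the C8 epimer and is inverted in step 15; the closest known reactions are intermolecular indium, zinc and chromium Barbier additions of 3-(bromomethyl)furan-2(5H)-one to aldehydes, indium allylations of lactols in water, and Barbier macrocyclisations of 2-(bromomethyl)acrylates to germacranolides.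

Step 10
Reactants: 15 (6R,7R,8S)-8,14-dihydroxygermacra-1(10),4,11(13)-trien-12,6-olide
Product: 16 (1R,6R,7R,8S,10S)-1,10-epoxy-8,14-dihydroxygermacra-4,11(13)-dien-12,6-olide
Conditions: Ti(OiPr)4 (10 mol %), L-(+)-diethyl tartrate (12 mol %), tBuOOH (2 equiv), 4 Å molecular sieves, CH2Cl2, −20 °C
Reagents that add atoms: tert-butyl hydroperoxide, CC(C)(C)OO
Why: Sharpless asymmetric epoxidation: the titanium tartrate binds the C14 allylic hydroxyl and with L-(+)-tartrate delivers oxygen to the C1=C10 face giving (1R,10S), the sense in which nerol gives its (2S,3R) epoxide; C4=C5 has no free allylic hydroxyl and the exocyclic methylene is electron-poor, so only this alkene reacts.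

Step 11
Reactants: 16 (1R,6R,7R,8S,10S)-1,10-epoxy-8,14-dihydroxygermacra-4,11(13)-dien-12,6-olide
Product: 17 (1R,6R,7R,8S,10S)-14-acetoxy-1,10-epoxy-8-hydroxygermacra-4,11(13)-dien-12,6-olide
Conditions: Ac2O (1.1 equiv), 2,4,6-collidine, CH2Cl2, −20 → 0 °C
Reagents that add atoms: acetic anhydride, CC(=O)OC(C)=O
Why: Sterically controlled acylation: with one equivalent of anhydride and a hindered pyridine base at low temperature the primary C14 alcohol is acetylated much faster than the hindered secondary C8 alcohol; no stereocentre is affected.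

Step 12
Reactants: 18 angelic acid [(2Z)-2-methylbut-2-enoic acid]
Product: 19 (2Z)-2-methylbut-2-en-1-ol
Conditions: LiAlH4, Et2O, 0 °C
Reagents that add atoms: none
Why: Hydride reduction of the carboxylic acid to the primary allylic alcohol; the trisubstituted alkene is not reduced and its Z geometry is kept.

Step 13
Reactants: 19 (2Z)-2-methylbut-2-en-1-ol
Product: 20 [(2R,3S)-2,3-dimethyloxiran-2-yl]methanol
Conditions: Ti(OiPr)4 (10 mol %), D-(−)-diethyl tartrate (12 mol %), tBuOOH, 4 Å molecular sieves, CH2Cl2, −20 °C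
Reagents that add atoms: tert-butyl hydroperoxide, CC(C)(C)OO
Why: Sharpless asymmetric epoxidation: for this (Z)-2,3-disubstituted allylic alcohol D-(−)-tartrate gives the (2R,3S) epoxy alcohol (the mirror image of the nerol-type result with L-(+)-tartrate), and syn oxygen transfer keeps the two methyl groups trans.

Step 14
Reactants: 20 [(2R,3S)-2,3-dimethyloxiran-2-yl]methanol
Product: 21 (2S,3S)-2,3-dimethyloxirane-2-carboxylic acid
Conditions: RuCl3 (2 mol %), NaIO4 (3 equiv), CCl4/MeCN/H2O, 0 °C → rt
Reagents that add atoms: water, O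
Why: Catalytic ruthenium tetroxide oxidation takes the primary alcohol through the aldehyde hydrate to the acid without opening the trisubstituted epoxide; the geometry is unchanged and the descriptors become (2S,3S) only because the carboxyl group outranks C3.

Step 15
Reactants: 17 (1R,6R,7R,8S,10S)-14-acetoxy-1,10-epoxy-8-hydroxygermacra-4,11(13)-dien-12,6-olide; 21 (2S,3S)-2,3-dimethyloxirane-2-carboxylic acid
Product: 22 (1R,4Z,6R,7R,8R,10S)-14-acetoxy-8-{[(2S,3S)-2,3-dimethyloxiran-2-yl]carbonyloxy}-1,10-epoxygermacra-4,11(13)-dien-12,6-olide (CNP0232260.1)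
Conditions: PPh3, DIAD (betaine pre-formed), toluene, 0 °C → rt
Reagents that add atoms: none
Why: Mitsunobu esterification: the C8 alcohol is activated as its alkoxyphosphonium ion and displaced by the carboxylate of 21 in an SN2 reaction with inversion, turning the (8S) carbinol of step 9 into the (8R) ester of the target; the betaine is pre-formed so that no free PPh3 can add to the α-methylene lactone.

## Compound list

1 | neryl acetate, (2Z)-3,7-dimethylocta-2,6-dien-1-yl acetate | CC(C)=CCC/C(C)=C\COC(C)=O | starting material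
2 | (2Z)-3-methyl-6-oxohex-2-en-1-yl acetate | O=CCC/C(C)=C\COC(C)=O | intermediate
3 | methyl 2-[bis(2,2,2-trifluoroethoxy)phosphoryl]acetate | COC(=O)CP(=O)(OCC(F)(F)F)OCC(F)(F)F | starting material
4 | methyl bromoacetate | COC(=O)CBr | starting material
5 | dimethyl 2-[bis(2,2,2-trifluoroethoxy)phosphoryl]butanedioate (racemic) | COC(=O)CC(C(=O)OC)P(=O)(OCC(F)(F)F)OCC(F)(F)F | intermediate
6 | dimethyl (2Z)-2-[(4Z)-6-acetoxy-4-methylhex-4-en-1-ylidene]butanedioate | CC(=O)OC/C=C(C)\CC/C=C(/CC(=O)OC)C(=O)OC | intermediate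
7 | (4Z)-4-[(4Z)-6-hydroxy-4-methylhex-4-en-1-ylidene]oxolan-2-ol (lactol) | OC1C/C(=C/CC/C(C)=C\CO)CO1 | intermediate
8 | (2Z,6Z)-6-(5-methoxyoxolan-3-ylidene)-3-methylhex-2-en-1-ol | COC1C/C(=C/CC/C(C)=C\CO)CO1 | intermediate
9 | (2Z,6Z)-6-(5-methoxyoxolan-3-ylidene)-3-methylhex-2-enal | COC1C/C(=C/CC/C(C)=C\C=O)CO1 | intermediate
10 | (3S,4Z,8Z)-8-(5-methoxyoxolan-3-ylidene)-5-methylocta-1,4-dien-3-ol | COC1C/C(=C/CC/C(C)=C\[C@@H](O)C=C)CO1 | intermediate
11 | 2-(bromomethyl)prop-2-enoic acid | C=C(CBr)C(=O)O | starting material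
12 | (3S,4Z,8Z)-8-(5-methoxyoxolan-3-ylidene)-5-methylocta-1,4-dien-3-yl 2-(bromomethyl)prop-2-enoate | COC1C/C(=C/CC/C(C)=C\[C@@H](OC(=O)C(=C)CBr)C=C)CO1 | intermediate
13 | (5R)-3-(bromomethyl)-5-[(1Z,5Z)-5-(5-methoxyoxolan-3-ylidene)-2-methylpent-1-en-1-yl]furan-2(5H)-one | COC1C/C(=C/CC/C(C)=C\[C@H]2OC(=O)C(CBr)=C2)CO1 | intermediate
14 | (5R)-3-(bromomethyl)-5-[(1Z,5Z)-5-(5-hydroxyoxolan-3-ylidene)-2-methylpent-1-en-1-yl]furan-2(5H)-one (lactol) | OC1C/C(=C/CC/C(C)=C\[C@H]2OC(=O)C(CBr)=C2)CO1 | intermediate
15 | (6R,7R,8S)-8,14-dihydroxygermacra-1(10),4,11(13)-trien-12,6-olide; C4=C5 Z, C2 cis to C14 on C1=C10; systematic: (3aR,4S,6Z,10Z,11aR)-4-hydroxy-6-(hydroxymethyl)-10-methyl-3-methylidene-3a,4,5,8,9,11a-hexahydrocyclodeca[b]furan-2(3H)-one | C=C1C(=O)O[C@@H]2/C=C(/C)CC/C=C(\CO)C[C@H](O)[C@@H]12 | intermediate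
16 | (1R,4Z,6R,7R,8S,10S)-1,10-epoxy-8,14-dihydroxygermacra-4,11(13)-dien-12,6-olide | C=C1C(=O)O[C@@H]2/C=C(/C)CC[C@H]3O[C@]3(CO)C[C@H](O)[C@@H]12 | intermediate
17 | (1R,4Z,6R,7R,8S,10S)-14-acetoxy-1,10-epoxy-8-hydroxygermacra-4,11(13)-dien-12,6-olide | C=C1C(=O)O[C@@H]2/C=C(/C)CC[C@H]3O[C@]3(COC(C)=O)C[C@H](O)[C@@H]12 | intermediate
18 | angelic acid, (2Z)-2-methylbut-2-enoic acid | C/C=C(/C)C(=O)O | starting material
19 | (2Z)-2-methylbut-2-en-1-ol | C/C=C(/C)CO | intermediate
20 | [(2R,3S)-2,3-dimethyloxiran-2-yl]methanol | OC[C@@]1(C)O[C@H]1C | intermediate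
21 | (2S,3S)-2,3-dimethyloxirane-2-carboxylic acid | OC(=O)[C@@]1(C)O[C@H]1C | intermediate
22 | (1R,4Z,6R,7R,8R,10S)-14-acetoxy-8-{[(2S,3S)-2,3-dimethyloxiran-2-yl]carbonyloxy}-1,10-epoxygermacra-4,11(13)-dien-12,6-olide (CNP0232260.1) | C=C1C(=O)O[C@@H]2/C=C(/C)CC[C@H]3O[C@]3(COC(C)=O)C[C@@H](OC(=O)[C@@]3(C)O[C@H]3C)[C@@H]12 | target

## Step count and risks

Total step count: 15. Longest linear sequence: 11 steps (1 → 2 → 6 → 8 → 9 → 10 → 12 → 13 → 15 → 16 → 17 → 22).

The tartrate enantiomers in steps 10 and 13 are assigned from the recalled outcome that L-(+)-tartrate gives (2S,3S)-epoxygeraniol and (2S,3R)-epoxynerol; if that recollection is wrong, both tartrates swap.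

Most likely to fail, first: step 9. The macrocyclisation must beat protonolysis of the allylindium and oligomerisation. The lactol releases its aldehyde only slowly and may aromatise to a 3-substituted furan in acid. The facial (C7) and C8 selectivities of the intramolecular reaction rest on transition-state reasoning, not precedent. The fallback sets out from 13 and comes back at 15:
- Displace the bromide of 13 with CH3CO2K in DMF to give {(5R)-5-[(1Z,5Z)-5-(5-methoxyoxolan-3-ylidene)-2-methylpent-1-en-1-yl]-2-oxo-2,5-dihydrofuran-3-yl}methyl acetate F1.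
- Hydrolyse the acetal with dilute aqueous HCl to the lactol {(5R)-5-[(1Z,5Z)-5-(5-hydroxyoxolan-3-ylidene)-2-methylpent-1-en-1-yl]-2-oxo-2,5-dihydrofuran-3-yl}methyl acetate F2.
- Close the ring with SmI2 in THF at high dilution. Here C8 is the reversed-polarity centre: the ketyl from the aldehyde form of F2 adds to C7 of the butenolide anti to the C5 chain, and the samarium enolate expels acetate to give the α-methylene lactone 15.

Second: step 15. A Mitsunobu inversion at a hindered secondary carbinol on a ten-membered ring with an α-quaternary acid may stall or eliminate. The fallback sets out from 17 (with 21) and comes back at 22: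
- Convert 17 with Tf2O and pyridine at −40 °C into (1R,4Z,6R,7S,8S,10S)-14-acetoxy-1,10-epoxy-8-(trifluoromethanesulfonyloxy)germacra-4,11(13)-dien-12,6-olide F3.
- Convert 21 with Cs2CO3 into caesium (2S,3S)-2,3-dimethyloxirane-2-carboxylate F4.
- Displace F3 with F4 and 18-crown-6 in toluene. An isolated sulfonate and a naked carboxylate replace the redox condensation and give 22, again with inversion at C8.

Third: step 4. The saturated ester may be over-reduced to the diol, or the lactol may aromatise during acetalisation. The fallback sets out from 2 (with 3) and comes back at 8: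
- Alkylate 3 with bromoacetaldehyde dimethyl acetal (NaH, DMF, 60 °C) to give methyl 2-[bis(2,2,2-trifluoroethoxy)phosphoryl]-4,4-dimethoxybutanoate F5.
- Olefinate 2 with F5 under the conditions of step 3 to give methyl (2Z,6Z)-8-acetoxy-2-(2,2-dimethoxyethyl)-6-methylocta-2,6-dienoate F6.
- Reduce F6 fully with iBu2AlH (−78 → 0 °C) to (2Z,6Z)-2-(2,2-dimethoxyethyl)-6-methylocta-2,6-diene-1,8-diol F7; C8 is already an acetal, so no partial reduction is needed.
- Catalytic PPTS in CH2Cl2 closes the cyclic methyl acetal 8 by intramolecular transacetalisation with the C14 hydroxyl.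

Further compounds

F1 | step 9 | {(5R)-5-[(1Z,5Z)-5-(5-methoxyoxolan-3-ylidene)-2-methylpent-1-en-1-yl]-2-oxo-2,5-dihydrofuran-3-yl}methyl acetate | COC1C/C(=C/CC/C(C)=C\[C@H]2OC(=O)C(COC(C)=O)=C2)CO1
F2 | step 9 | {(5R)-5-[(1Z,5Z)-5-(5-hydroxyoxolan-3-ylidene)-2-methylpent-1-en-1-yl]-2-oxo-2,5-dihydrofuran-3-yl}methyl acetate | OC1C/C(=C/CC/C(C)=C\[C@H]2OC(=O)C(COC(C)=O)=C2)CO1
F3 | step 15 | (1R,4Z,6R,7S,8S,10S)-14-acetoxy-1,10-epoxy-8-(trifluoromethanesulfonyloxy)germacra-4,11(13)-dien-12,6-olide | C=C1C(=O)O[C@@H]2/C=C(/C)CC[C@H]3O[C@]3(COC(C)=O)C[C@H](OS(=O)(=O)C(F)(F)F)[C@@H]12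
F4 | step 15 | caesium (2S,3S)-2,3-dimethyloxirane-2-carboxylate | [Cs+].[O-]C(=O)[C@@]1(C)O[C@H]1C
F5 | step 4 | methyl 2-[bis(2,2,2-trifluoroethoxy)phosphoryl]-4,4-dimethoxybutanoate | COC(=O)C(CC(OC)OC)P(=O)(OCC(F)(F)F)OCC(F)(F)F
F6 | step 4 | methyl (2Z,6Z)-8-acetoxy-2-(2,2-dimethoxyethyl)-6-methylocta-2,6-dienoate | CC(=O)OC/C=C(C)\CC/C=C(/CC(OC)OC)C(=O)OC
F7 | step 4 | (2Z,6Z)-2-(2,2-dimethoxyethyl)-6-methylocta-2,6-diene-1,8-diol | OC/C=C(C)\CC/C=C(/CC(OC)OC)CO
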